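**Retrosynthetic overview**
1. Target ⇒ tri-O-benzyl all-cis oxan-4-ol ⇒ cis-2,6-disubstituted oxan-4-one. Hydrogenolysis comes last, and axial hydride delivery sets C4.
2. Oxan-4-one ⇒ one-carbon ring expansion of an (S)-5-substituted oxolan-3-one. The ring A–CH carbene carbon is stitched into the O–CH2 bond through an oxonium ylide and a stepwise 1,2-shift. This makes the six-membered ring, the C1–C2 bond of the heptane chain and the benzylic centre.
3. Oxolan-3-one ⇒ (S)-homopropargylic alcohol (gold alkyne oxidation/O–H insertion) ⇒ 3-arylpropanal + propargyl bromide (asymmetric Nozaki–Hiyama–Kishi) ⇒ 4-iodophenol + allyl alcohol (Heck).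
4. Carbene source ⇒ tosylhydrazone of 3,4-bis(benzyloxy)-5-methoxybenzaldehyde ⇒ syringaldehyde ⇒ p-cresol.
5. Ring order: both benzene rings come with the starting materials. The five-membered oxacycle is closed first and then enlarged to the six-membered ring.

Assumption: the SMILES is read as (2S,4R,6S), the all-cis, all-equatorial oxane, and the ligand antipode in step 8 is the one that gives Re-face addition (otherwise its mirror image is used).

**Step 1**
Reactants: 1 4-methylphenol (p-cresol)
Product: 4 3,5-dibromo-4-hydroxybenzaldehyde, via 2,6-dibromo-4-methylphenol 2 (not isolated), via 2,6-dibromo-4-(dibromomethyl)phenol 3 (not isolated)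
Conditions: Br2 (2.05 equiv), o-dichlorobenzene, 35–40 °C; Br2 (2.05 equiv), 150–160 °C; H2O, 100 °C
Reagents that add atoms: bromine, BrBr; water, O
Why: Electrophilic aromatic bromination fills both positions ortho to the OH, hot bromine takes the para-methyl group to the benzal dibromide (side-chain bromination), and gem-dihalide hydrolysis gives the aldehyde, with no stereocentre involved.

**Step 2**
Reactants: 4 3,5-dibromo-4-hydroxybenzaldehyde
Product: 5 4-hydroxy-3,5-dimethoxybenzaldehyde (syringaldehyde)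
Conditions: NaOMe (5 equiv), CuCl (0.2 equiv), DMF/MeOH, 100–110 °C; then aq HCl
Reagents that add atoms: sodium methoxide, C[O-].[Na+]
Why: Copper-catalysed Ullmann-type methoxylation replaces both aryl bromides, and the aldehyde has no alpha hydrogen and survives.

**Step 3**
Reactants: 5 syringaldehyde
Product: 6 3,4-dihydroxy-5-methoxybenzaldehyde
Conditions: AlCl3 (1.2 equiv), pyridine (4.5 equiv), CH2Cl2, reflux, 24 h; then 2 M HCl
Reagents that add atoms: none
Why: In this chelation-controlled Lewis-acid ether cleavage the aluminium phenolate activates one flanking OMe for SN2 demethylation, the catecholate chelate then shuts off the second, and the two OMe groups are equivalent so only one product can form.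

**Step 4**
Reactants: 6 3,4-dihydroxy-5-methoxybenzaldehyde
Product: 7 3,4-bis(benzyloxy)-5-methoxybenzaldehyde
Conditions: BnBr (2.3 equiv), K2CO3 (3 equiv), DMF, 60 °C
Reagents that add atoms: benzyl bromide, BrCc1ccccc1
Why: Williamson etherification masks both acidic O–H groups, which would otherwise quench the carbene in step 10.

**Step 5**
Reactants: 7 3,4-bis(benzyloxy)-5-methoxybenzaldehyde
Product: 8 (E)-N'-[3,4-bis(benzyloxy)-5-methoxybenzylidene]-4-methylbenzenesulfonohydrazide
Conditions: TsNHNH2 (1.05 equiv), MeOH, rt, 2 h; filter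
Reagents that add atoms: 4-methylbenzenesulfonohydrazide, Cc1ccc(cc1)S(=O)(=O)NN
Why: Hydrazone condensation gives a crystalline, water-free carbene precursor.

**Step 6**
Reactants: 9 4-iodophenol
Product: 10 1-(benzyloxy)-4-iodobenzene
Conditions: BnBr (1.1 equiv), K2CO3 (1.5 equiv), acetone, reflux
Reagents that add atoms: benzyl bromide, BrCc1ccccc1
Why: Williamson etherification protects the ring B phenol with the same group as ring A, so one final operation removes all three.

**Step 7**
Reactants: 10 1-(benzyloxy)-4-iodobenzene; 11 prop-2-en-1-ol (allyl alcohol)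
Product: 12 3-[4-(benzyloxy)phenyl]propanal
Conditions: Pd(OAc)2 (2 mol %), Bu4NCl (1 equiv), NaHCO3 (2.5 equiv), DMF, 50 °C
Reagents that add atoms: none
Why: In this Heck arylation under Jeffery conditions the aryl group adds to the terminal carbon, and beta-hydride elimination towards the carbinol gives the enol and hence the aldehyde.

**Step 8**
Reactants: 12 3-[4-(benzyloxy)phenyl]propanal; 13 3-bromoprop-1-yne (propargyl bromide)
Product: 15 (3S)-1-[4-(benzyloxy)phenyl]hex-5-yn-3-ol, via trimethylsilyl ether 14 (not isolated)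
Conditions: CrCl2 (10 mol %), chiral 1,8-bis(4-isopropyl-4,5-dihydrooxazol-2-yl)-3,6-diphenylcarbazole ligand (11 mol %), Mn powder (2 equiv), Me3SiCl (2 equiv), iPr2NEt (30 mol %), THF, 0 °C to rt; then 1 M HCl
Reagents that add atoms: none
Why: In this catalytic asymmetric Nozaki–Hiyama–Kishi propargylation the Mn-recycled low-valent chromium turns 13 into an allenyl-metal nucleophile that adds by a closed SE2' transition state in the tridentate chiral pocket to the Re face of 12, which sets the S carbinol centre (later C6), while Me3SiCl releases the catalyst as 14.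

**Step 9**
Reactants: 15 (3S)-1-[4-(benzyloxy)phenyl]hex-5-yn-3-ol
Product: 16 (5S)-5-{2-[4-(benzyloxy)phenyl]ethyl}oxolan-3-one
Conditions: Ph3PAuNTf2 (5 mol %), 3,5-dichloropyridine N-oxide (2 equiv), MsOH (1.2 equiv), ClCH2CH2Cl, rt
Reagents that add atoms: 3,5-dichloropyridine N-oxide, [O-][n+]1cc(Cl)cc(Cl)c1
Why: In this gold-catalysed alkyne oxidation the N-oxide adds to the internal alkyne carbon, N–O cleavage leaves an alpha-oxo gold carbene at the terminal carbon, and intramolecular O–H insertion closes the five-membered ring without touching the carbinol C–O bond, so S is kept.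

**Step 10**
Reactants: 8 tosylhydrazone of 3,4-bis(benzyloxy)-5-methoxybenzaldehyde; 16 (5S)-5-{2-[4-(benzyloxy)phenyl]ethyl}oxolan-3-one
Product: 19 (2S,6S)-2-[3,4-bis(benzyloxy)-5-methoxyphenyl]-6-{2-[4-(benzyloxy)phenyl]ethyl}oxan-4-one (2,6-cis), via aryldiazomethane 17 (not isolated), via oxonium ylide 18 (not isolated)
Conditions: 8 (2.0 equiv), NaH (2.0 equiv), THF, 0 °C to rt, solvent swap to PhCF3; 16 (1.0 equiv), Rh2(OAc)4 (2 mol %), BnEt3NCl (10 mol %), 4 Å MS, 40 °C, 16 h
Reagents that add atoms: none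
Why: Proposed new method: slow Bamford–Stevens release of 17 and its capture by Rh2(OAc)4 give an electrophilic rhodium benzylidene, which is attacked by the only dialkyl-ether oxygen present, the ring O of 16, to give ylide 18; in 18 the carbanion lone pair pushes and the ketone pulls, so the O–C2 bond breaks to a tethered enolate/aryl-stabilised (E)-oxocarbenium pair that recombines at carbon, which is a stepwise, non-concerted Stevens 1,2-shift of the alpha-keto CH2 from O to the ylide carbon and enlarges the five-membered ring to the oxan-4-one; closure through a chair that places both substituents equatorial sets C2 as S (2,6-cis) under control of C6, whose C–O bond is never broken; the closest known reaction types are the carbene-induced oxonium-ylide Stevens ring expansion of oxetanes to oxolanes and the Petasis–Ferrier rearrangement, which passes through the same kind of ion pair, whereas carbene insertion into the C–O bond of an unstrained oxolan-3-one has not been shown.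

**Step 11**
Reactants: 19 (2S,6S)-oxan-4-one
Product: 20 (2S,4R,6S)-2-[3,4-bis(benzyloxy)-5-methoxyphenyl]-6-{2-[4-(benzyloxy)phenyl]ethyl}oxan-4-ol (all-cis)
Conditions: NaBH4 (1.5 equiv), MeOH/THF 4:1, −20 °C
Reagents that add atoms: none
Why: In this substrate-controlled ketone reduction the small hydride attacks the chair-locked diequatorial ketone along the axial trajectory and gives the equatorial 4R alcohol.

**Step 12**
Reactants: 20 (2S,4R,6S)-tri-O-benzyl oxan-4-ol
Product: 21 (2S,4R,6S)-2-(3,4-dihydroxy-5-methoxyphenyl)-6-[2-(4-hydroxyphenyl)ethyl]oxan-4-ol (target)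
Conditions: H2 (1 atm), 10% Pd/C, EtOAc/MeOH 1:1, rt, 3 h; work-up under argon
Reagents that add atoms: none
Why: Catalytic hydrogenolysis cleaves the three aryl benzyl ethers much faster than the secondary dialkyl benzylic C2–O bond of the ring, and no stereocentre is touched.

**Compound list**
1 | 4-methylphenol (p-cresol) | Cc1ccc(O)cc1 | starting material
2 | 2,6-dibromo-4-methylphenol | Cc1cc(Br)c(O)c(Br)c1 | intermediate
3 | 2,6-dibromo-4-(dibromomethyl)phenol | BrC(Br)c1cc(Br)c(O)c(Br)c1 | intermediate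
4 | 3,5-dibromo-4-hydroxybenzaldehyde | O=Cc1cc(Br)c(O)c(Br)c1 | intermediate
5 | 4-hydroxy-3,5-dimethoxybenzaldehyde | COc1cc(C=O)cc(OC)c1O | intermediate
6 | 3,4-dihydroxy-5-methoxybenzaldehyde | COc1cc(C=O)cc(O)c1O | intermediate
7 | 3,4-bis(benzyloxy)-5-methoxybenzaldehyde | COc1cc(C=O)cc(OCc2ccccc2)c1OCc1ccccc1 | intermediate
8 | (E)-N'-[3,4-bis(benzyloxy)-5-methoxybenzylidene]-4-methylbenzenesulfonohydrazide | COc1cc(/C=N/NS(=O)(=O)c2ccc(C)cc2)cc(OCc2ccccc2)c1OCc1ccccc1 | intermediate
9 | 4-iodophenol | Oc1ccc(I)cc1 | starting material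
10 | 1-(benzyloxy)-4-iodobenzene | Ic1ccc(OCc2ccccc2)cc1 | intermediate
11 | prop-2-en-1-ol | C=CCO | starting material
12 | 3-[4-(benzyloxy)phenyl]propanal | O=CCCc1ccc(OCc2ccccc2)cc1 | intermediate
13 | 3-bromoprop-1-yne | C#CCBr | starting material
14 | (3S)-1-[4-(benzyloxy)phenyl]hex-5-yn-3-yl trimethylsilyl ether | C#CC[C@H](CCc1ccc(OCc2ccccc2)cc1)O[Si](C)(C)C | intermediate
15 | (3S)-1-[4-(benzyloxy)phenyl]hex-5-yn-3-ol | C#CC[C@H](CCc1ccc(OCc2ccccc2)cc1)O | intermediate
16 | (5S)-5-{2-[4-(benzyloxy)phenyl]ethyl}oxolan-3-one | O=C1C[C@H](CCc2ccc(OCc3ccccc3)cc2)OC1 | intermediate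
17 | 1,2-bis(benzyloxy)-5-(diazomethyl)-3-methoxybenzene | COc1cc(C=[N+]=[N-])cc(OCc2ccccc2)c1OCc1ccccc1 | intermediate
18 | oxonium ylide: (5S)-1-{[3,4-bis(benzyloxy)-5-methoxyphenyl]methanidyl}-5-{2-[4-(benzyloxy)phenyl]ethyl}-3-oxooxolan-1-ium | COc1cc([CH-][O+]2CC(=O)C[C@@H]2CCc2ccc(OCc3ccccc3)cc2)cc(OCc2ccccc2)c1OCc1ccccc1 | intermediate
19 | (2S,6S)-2-[3,4-bis(benzyloxy)-5-methoxyphenyl]-6-{2-[4-(benzyloxy)phenyl]ethyl}oxan-4-one | COc1cc([C@@H]2CC(=O)C[C@H](CCc3ccc(OCc4ccccc4)cc3)O2)cc(OCc2ccccc2)c1OCc1ccccc1 | intermediate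
20 | (2S,4R,6S)-2-[3,4-bis(benzyloxy)-5-methoxyphenyl]-6-{2-[4-(benzyloxy)phenyl]ethyl}oxan-4-ol | COc1cc([C@@H]2C[C@H](O)C[C@H](CCc3ccc(OCc4ccccc4)cc3)O2)cc(OCc2ccccc2)c1OCc1ccccc1 | intermediate
21 | (2S,4R,6S)-2-(3,4-dihydroxy-5-methoxyphenyl)-6-[2-(4-hydroxyphenyl)ethyl]oxan-4-ol | COc1cc([C@@H]2C[C@H](O)C[C@H](CCc3ccc(O)cc3)O2)cc(O)c1O | target

**Step count**
Total steps: 12.
Longest linear sequence: 8 (steps 1, 2, 3, 4, 5, 10, 11, 12).

**Three steps most likely to fail**

**Step 10 (the proposed new ring expansion).**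
- The carbene may dimerise to the stilbene or azine.
- It may attack the ketone oxygen, giving a carbonyl ylide and then an epoxide.
- A proton shift within 18 followed by migration of the benzylic group would give a 2-(arylmethyl)oxolan-3-one that is not ring-expanded.
- Part of the product may be the 2,6-trans isomer.

The fallback uses known chemistry, sets out from 15 and 7, and comes back at 19. Markovnikov hydration of the alkyne of 15 (Ph3PAuNTf2 cat., wet 1,4-dioxane) gives (4S)-6-[4-(benzyloxy)phenyl]-4-hydroxyhexan-2-one F1. Its dianion (LiN(iPr)2, 2.2 equiv, THF, −78 °C, kinetic methyl-side enolate) adds to aldehyde 7. This gives (5S)-1-[3,4-bis(benzyloxy)-5-methoxyphenyl]-7-[4-(benzyloxy)phenyl]-1,5-dihydroxyheptan-3-one F2 as a mixture of C1 epimers. Amberlyst-15 in CH2Cl2 dehydrates the electron-rich benzylic alcohol to (1E,5S)-1-[3,4-bis(benzyloxy)-5-methoxyphenyl]-7-[4-(benzyloxy)phenyl]-5-hydroxyhept-1-en-3-one F3. F3 closes in the same flask by thermodynamically controlled 6-endo oxa-Michael addition to the cis ketone 19.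

**Step 8 (asymmetric propargylation).** The enantiomeric excess may be too low for this unbranched aldehyde, and some allenyl carbinol may form. The fallback sets out from 12 and comes back at 15.
- Corey–Chaykovsky methylenation (trimethylsulfonium iodide, NaH, DMSO/THF) gives racemic 2-{2-[4-(benzyloxy)phenyl]ethyl}oxirane F4.
- Hydrolytic kinetic resolution uses (S,S)-[N,N'-bis(3,5-di-tert-butylsalicylidene)cyclohexane-1,2-diaminato]cobalt acetate (0.5 mol %) and water (0.55 equiv).
- The resolution leaves (2S)-2-{2-[4-(benzyloxy)phenyl]ethyl}oxirane F5 and removes the antipode as (2R)-4-[4-(benzyloxy)phenyl]butane-1,2-diol F6.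
- LiC≡CH·H2NCH2CH2NH2 in DMSO opens F5 at the CH2 terminus and gives 15 with the stereocentre untouched.

**Step 9 (gold alkyne oxidation).** The alpha-oxo gold carbene may be over-oxidised by a second N-oxide or trapped by mesylate. The fallback avoids a carbene, sets out from 15, and comes back at 16.
- NBS with AgNO3 (10 mol %) in acetone gives (3S)-1-[4-(benzyloxy)phenyl]-6-bromohex-5-yn-3-ol F7.
- Hydration of the bromoalkyne ((XPhos)AuNTf2 cat., H2O, ClCH2CH2Cl, rt) gives (4S)-6-[4-(benzyloxy)phenyl]-1-bromo-4-hydroxyhexan-2-one F8.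
- K2CO3 in acetone at 0 °C closes the ring by 5-exo-tet Williamson displacement to 16.

**Further compounds**
F1 | step 10 | (4S)-6-[4-(benzyloxy)phenyl]-4-hydroxyhexan-2-one | CC(=O)C[C@H](CCc1ccc(OCc2ccccc2)cc1)O
F2 | step 10 | (5S)-1-[3,4-bis(benzyloxy)-5-methoxyphenyl]-7-[4-(benzyloxy)phenyl]-1,5-dihydroxyheptan-3-one (C1 epimers) | COc1cc(C(O)CC(=O)C[C@H](CCc2ccc(OCc3ccccc3)cc2)O)cc(OCc2ccccc2)c1OCc1ccccc1
F3 | step 10 | (1E,5S)-1-[3,4-bis(benzyloxy)-5-methoxyphenyl]-7-[4-(benzyloxy)phenyl]-5-hydroxyhept-1-en-3-one | COc1cc(/C=C/C(=O)C[C@H](CCc2ccc(OCc3ccccc3)cc2)O)cc(OCc2ccccc2)c1OCc1ccccc1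
F4 | step 8 | racemic 2-{2-[4-(benzyloxy)phenyl]ethyl}oxirane | C1OC1CCc1ccc(OCc2ccccc2)cc1
F5 | step 8 | (2S)-2-{2-[4-(benzyloxy)phenyl]ethyl}oxirane | C1[C@H](CCc2ccc(OCc3ccccc3)cc2)O1
F6 | step 8 | (2R)-4-[4-(benzyloxy)phenyl]butane-1,2-diol | OC[C@@H](CCc1ccc(OCc2ccccc2)cc1)O
F7 | step 9 | (3S)-1-[4-(benzyloxy)phenyl]-6-bromohex-5-yn-3-ol | BrC#CC[C@H](CCc1ccc(OCc2ccccc2)cc1)O
F8 | step 9 | (4S)-6-[4-(benzyloxy)phenyl]-1-bromo-4-hydroxyhexan-2-one | BrCC(=O)C[C@H](CCc1ccc(OCc2ccccc2)cc1)O
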